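Retrosynthesis: the O3–S and O7–S bonds and the benzyl group on O3' go first; ring C is returned to the dihydro level and opened at O1–C2; ring A is cut at C4a–C8a (the same bond as C4a–C5 while ring C is open).
Ring A itself offers that cut: its oxygens sit on the alternate carbons C5, C7 and C8a and the acyl carbon C4 hangs on C4a, the mark of three acetate units closed by a Claisen condensation, so ring A unfolds to a 3,5,7-trioxo ester stored as a 4-hydroxy-2-pyranone.
The pyranone side chain is cut at its CH2–CO bond (triacetic acid lactone plus an α-alkoxycinnamoyl N-methoxy-N-methylamide) and at the cinnamoyl C=C bond (O-benzylisovanillin plus a glycolate ester).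
Forward order: chain assembly (aldol condensation, amide, dianion acylation), ring A by Claisen folding, ring C by oxa-Michael closure and dehydrogenation, then sulfation and debenzylation; ring B is bought with the aldehyde.
O3 is carried as a methoxymethyl ether and O3' as a benzyl ether, so that O3 and O7 are sulfated while O3' is still masked and O5 is held back by its hydrogen bond to the C4 carbonyl.
Stereochemistry: the target has no stereocentre; the enol ether geometry and the two transient centres of the flavanone disappear when ring C becomes aromatic.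

Key step: step 5

Assumption: the target is the free bis(hydrogen sulfate) as drawn; 15 and 16 are written in this acid form, although they would be handled as ammonium salts until the cation exchange that closes step 9.

Step 1
Reactants: 1 methyl glycolate
Product: 2 methyl 2-(methoxymethoxy)acetate
Conditions: MOMCl, iPr2NEt, CH2Cl2, 0 °C → rt
Reagents that add atoms: chloromethyl methyl ether, COCCl
Why: O-alkylation of the primary alcohol by the reactive α-chloro ether under amine base is the standard methoxymethyl protection and should leave the methyl ester untouched.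

Step 2
Reactants: 2 methyl 2-(methoxymethoxy)acetate; 3 3-(benzyloxy)-4-methoxybenzaldehyde (O-benzylisovanillin)
Product: 6 methyl (Z)-3-[3-(benzyloxy)-4-methoxyphenyl]-2-(methoxymethoxy)prop-2-enoate, via aldol adduct 4 (not isolated), via aldol mesylate 5 (not isolated)
Conditions: LiN(iPr)2, THF, −78 °C; 3, −78 °C; MsCl, −78 → 0 °C; DBU, rt
Reagents that add atoms: none
Why: Lithium enolate aldol addition, O-mesylation of the aldolate and DBU-promoted E1cB elimination make up a standard aldol condensation for α-alkoxy esters and should give mainly the (Z)-enol ether with the aryl group trans to the ester, the geometry being of no consequence because ring C later absorbs this double bond.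

Step 3
Reactants: 6 methyl (Z)-3-[3-(benzyloxy)-4-methoxyphenyl]-2-(methoxymethoxy)prop-2-enoate
Product: 7 (Z)-3-[3-(benzyloxy)-4-methoxyphenyl]-N-methoxy-2-(methoxymethoxy)-N-methylprop-2-enamide
Conditions: MeNH(OMe)·HCl, iPrMgCl, THF, −20 → 0 °C
Reagents that add atoms: N,O-dimethylhydroxylamine hydrochloride, CNOC.Cl
Why: Aminolysis of the ester by the chloromagnesium amide of N,O-dimethylhydroxylamine is the usual direct ester-to-N-methoxy-N-methylamide conversion and should attack only the ester carbonyl, leaving the enol ether, the acetal and the benzyl ether alone.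

Step 4
Reactants: 7 (Z)-3-[3-(benzyloxy)-4-methoxyphenyl]-N-methoxy-2-(methoxymethoxy)-N-methylprop-2-enamide; 8 4-hydroxy-6-methyl-2H-pyran-2-one
Product: 9 6-[(Z)-4-[3-(benzyloxy)-4-methoxyphenyl]-3-(methoxymethoxy)-2-oxobut-3-en-1-yl]-4-hydroxy-2H-pyran-2-one
Conditions: 8, LiN(iPr)2 (2.2 equiv per 8), THF, −78 °C; then 7, −78 → −20 °C; cold dilute HCl to pH 4
Reagents that add atoms: none
Why: The dianion of the hydroxypyranone reacts at its methyl carbon, the most basic site, and acylation by an N-methoxy-N-methylamide (Weinreb ketone synthesis) stops at the chelated tetrahedral adduct, so the ketone should be released only on work-up, while conjugate addition is disfavoured by the α-alkoxy and β-aryl donors.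

Step 5
Reactants: 9 6-[(Z)-4-[3-(benzyloxy)-4-methoxyphenyl]-3-(methoxymethoxy)-2-oxobut-3-en-1-yl]-4-hydroxy-2H-pyran-2-one
Product: 11 (Z)-3-[3-(benzyloxy)-4-methoxyphenyl]-2-(methoxymethoxy)-1-(2,4,6-trihydroxyphenyl)prop-2-en-1-one, via magnesium-chelated triketo ester 10 (not isolated)
Conditions: Mg(OMe)2, MeOH, reflux, argon; cold dilute HCl to pH 4
Reagents that add atoms: none
Why: Methoxide opens the lactone of 9 to the methyl 3,5,7-trioxo ester 10, held as a magnesium chelate, whose C6 methylene (flanked by the C5 and C7 carbonyls and the most acidic carbon of the chain) attacks the ester carbon C1; methoxide leaves and the cyclic triketone enolises to the phloroglucinol ring. The closest known reaction type is the magnesium methoxide rearrangement of 6-(2-oxoalkyl)-4-hydroxy-2-pyranones to acylphloroglucinols, an intramolecular Claisen (Dieckmann-type) condensation, applied here to an α-alkoxycinnamoyl side chain. Ring A closes in a 6-(enolendo)-exo-trig mode and the new bond is C4a–C8a. No stereocentre is created and the (Z)-enol ether is a spectator. The step needs Claisen folding (C6 onto C1) and not aldol folding (C2 onto the C7 ketone): divalent magnesium chelates the tricarbonyl array and places the C5–C7 enolate next to the activated ester, and C7 is the carbonyl of a cross-conjugated, donor-substituted α-alkoxy enone and so a poor and hindered electrophile. The methoxymethyl and benzyl ethers are inert to methoxide, and in base the chalcone phenoxide is the favoured form, so ring C should stay open until step 6.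

Step 6
Reactants: 11 (Z)-3-[3-(benzyloxy)-4-methoxyphenyl]-2-(methoxymethoxy)-1-(2,4,6-trihydroxyphenyl)prop-2-en-1-one
Product: 12 rac-(2R,3R)-2-[3-(benzyloxy)-4-methoxyphenyl]-5,7-dihydroxy-3-(methoxymethoxy)-2,3-dihydro-4H-chromen-4-one (trans)
Conditions: NaOAc, EtOH, reflux
Reagents that add atoms: none
Why: Base-catalysed chalcone–flavanone isomerisation (6-endo-trig oxa-Michael addition of a 2'-hydroxyl) is favoured for 2',6'-dihydroxychalcones because the product keeps a hydrogen-bonded 5-hydroxyl, and reversible ring closure together with enolisation at C3 should settle on the trans (diequatorial) racemate, whose two centres are erased in step 7.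

Step 7
Reactants: 12 rac-(2R,3R)-2-[3-(benzyloxy)-4-methoxyphenyl]-5,7-dihydroxy-3-(methoxymethoxy)-2,3-dihydro-4H-chromen-4-one
Product: 14 2-[3-(benzyloxy)-4-methoxyphenyl]-3,5,7-trihydroxy-4H-chromen-4-one, via trans-dihydroflavonol 13 (not isolated)
Conditions: HCl, MeOH, 50 °C; evaporate; then I2, KOAc, AcOH, 100 °C
Reagents that add atoms: none
Why: Acid methanolysis removes the acetal-type methoxymethyl ether without touching the aryl benzyl ether, and the free dihydroflavonol is then dehydrogenated by iodine under acetate buffering (iodination of the enol at C3, loss of HI to the 3,4-dione, tautomerisation), the classical dihydroflavonol-to-flavonol oxidation that tolerates free 5- and 7-hydroxyls.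

Step 8
Reactants: 14 2-[3-(benzyloxy)-4-methoxyphenyl]-3,5,7-trihydroxy-4H-chromen-4-one
Product: 15 2-[3-(benzyloxy)-4-methoxyphenyl]-5-hydroxy-4-oxo-4H-chromene-3,7-diyl bis(hydrogen sulfate)
Conditions: SO3·NMe3 (excess), Et3N, DMF, 50 °C
Reagents that add atoms: sulfur trioxide–trimethylamine complex, C[N+](C)(C)S(=O)(=O)[O-]
Why: O-Sulfation of phenols with an amine–sulfur trioxide complex takes the acidic 7-hydroxyl and the enolic 3-hydroxyl, whereas the 5-hydroxyl is held back by its strong hydrogen bond to the C4 carbonyl and O3' is blocked as the benzyl ether, so exhaustive treatment should stop at the 3,7-disulfate.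

Step 9
Reactants: 15 2-[3-(benzyloxy)-4-methoxyphenyl]-5-hydroxy-4-oxo-4H-chromene-3,7-diyl bis(hydrogen sulfate)
Product: 16 5-hydroxy-2-(3-hydroxy-4-methoxyphenyl)-4-oxo-4H-chromene-3,7-diyl bis(hydrogen sulfate) (CNP0574123.0)
Conditions: H2 (1 atm), Pd/C, MeOH–H2O, rt; then Dowex 50W (H+ form), H2O, 0 °C, freeze-drying
Reagents that add atoms: none
Why: Hydrogenolysis of an aryl benzyl ether over Pd/C leaves aryl sulfate esters and the chromone double bond untouched, and a brief cation exchange in the cold should deliver the acid form before the labile 3-sulfate can hydrolyse.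

Compound list
1 | methyl glycolate (methyl 2-hydroxyacetate) | COC(=O)CO | starting material
2 | methyl 2-(methoxymethoxy)acetate | COCOCC(=O)OC | intermediate
3 | 3-(benzyloxy)-4-methoxybenzaldehyde (O-benzylisovanillin) | COc1ccc(C=O)cc1OCc1ccccc1 | starting material
4 | methyl 3-[3-(benzyloxy)-4-methoxyphenyl]-3-hydroxy-2-(methoxymethoxy)propanoate (aldol adduct, present as its lithium alkoxide; syn/anti mixture, racemic, centres undefined) | COCOC(C(=O)OC)C(O)c1ccc(OC)c(OCc2ccccc2)c1 | intermediate
5 | methyl 3-[3-(benzyloxy)-4-methoxyphenyl]-2-(methoxymethoxy)-3-[(methylsulfonyl)oxy]propanoate (diastereomer mixture, racemic, centres undefined) | COCOC(C(=O)OC)C(OS(C)(=O)=O)c1ccc(OC)c(OCc2ccccc2)c1 | intermediate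
6 | methyl (Z)-3-[3-(benzyloxy)-4-methoxyphenyl]-2-(methoxymethoxy)prop-2-enoate | COc1ccc(/C=C(\OCOC)C(=O)OC)cc1OCc1ccccc1 | intermediate
7 | (Z)-3-[3-(benzyloxy)-4-methoxyphenyl]-N-methoxy-2-(methoxymethoxy)-N-methylprop-2-enamide | COc1ccc(/C=C(\OCOC)C(=O)N(C)OC)cc1OCc1ccccc1 | intermediate
8 | 4-hydroxy-6-methyl-2H-pyran-2-one (triacetic acid lactone) | Cc1cc(O)cc(=O)o1 | starting material
9 | 6-[(Z)-4-[3-(benzyloxy)-4-methoxyphenyl]-3-(methoxymethoxy)-2-oxobut-3-en-1-yl]-4-hydroxy-2H-pyran-2-one | COc1ccc(/C=C(\OCOC)C(=O)Cc2cc(O)cc(=O)o2)cc1OCc1ccccc1 | intermediate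
10 | methyl (Z)-9-[3-(benzyloxy)-4-methoxyphenyl]-8-(methoxymethoxy)-3,5,7-trioxonon-8-enoate (present as its magnesium chelate) | COc1ccc(/C=C(\OCOC)C(=O)CC(=O)CC(=O)CC(=O)OC)cc1OCc1ccccc1 | intermediate
11 | (Z)-3-[3-(benzyloxy)-4-methoxyphenyl]-2-(methoxymethoxy)-1-(2,4,6-trihydroxyphenyl)prop-2-en-1-one | COc1ccc(/C=C(\OCOC)C(=O)c2c(O)cc(O)cc2O)cc1OCc1ccccc1 | intermediate
12 | rac-(2R,3R)-2-[3-(benzyloxy)-4-methoxyphenyl]-5,7-dihydroxy-3-(methoxymethoxy)-2,3-dihydro-4H-chromen-4-one (trans; one enantiomer drawn) | COc1ccc([C@@H]2[C@@H](OCOC)C(=O)c3c(O)cc(O)cc3O2)cc1OCc1ccccc1 | intermediate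
13 | rac-(2R,3R)-2-[3-(benzyloxy)-4-methoxyphenyl]-3,5,7-trihydroxy-2,3-dihydro-4H-chromen-4-one (trans; one enantiomer drawn) | COc1ccc([C@@H]2[C@@H](O)C(=O)c3c(O)cc(O)cc3O2)cc1OCc1ccccc1 | intermediate
14 | 2-[3-(benzyloxy)-4-methoxyphenyl]-3,5,7-trihydroxy-4H-chromen-4-one (3'-O-benzyltamarixetin) | COc1ccc(-c2oc3cc(O)cc(O)c3c(=O)c2O)cc1OCc1ccccc1 | intermediate
15 | 2-[3-(benzyloxy)-4-methoxyphenyl]-5-hydroxy-4-oxo-4H-chromene-3,7-diyl bis(hydrogen sulfate) | COc1ccc(-c2oc3cc(OS(=O)(=O)O)cc(O)c3c(=O)c2OS(=O)(=O)O)cc1OCc1ccccc1 | intermediate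
16 | 5-hydroxy-2-(3-hydroxy-4-methoxyphenyl)-4-oxo-4H-chromene-3,7-diyl bis(hydrogen sulfate) | COc1ccc(-c2oc3cc(OS(=O)(=O)O)cc(O)c3c(=O)c2OS(=O)(=O)O)cc1O | target

Total step count: 9. Longest linear sequence: 9 steps (1 → 2 → 6 → 7 → 9 → 11 → 12 → 14 → 15 → 16); 3 and 8 enter as purchased compounds.

Steps most likely to fail

Step 5 (key step). The pyranone is present as its unreactive 4-oxido anion and may open too slowly, so that the long reflux lets methoxide add to the enone and cleave the side chain, or lets the opened chain close in the aldol sense. The fallback builds the open-chain ester directly instead of unmasking it, and sets out from 7 and 8. Methanolysis of 8 with Mg(OMe)2 in methanol would give methyl 3,5-dioxohexanoate F1. Its trianion (LiN(iPr)2, 3.3 equiv, THF, −78 → 0 °C) would be acylated at the terminal methyl carbon by amide 7 to give the triketo ester 10, this time isolated. Claisen closure of 10 with Mg(OMe)2 in methanol at room temperature, where no lactone has to be opened, comes back to the route at 11.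

Step 4. The sparingly soluble dianion may act mainly as a base or add slowly, so that proton transfer, conjugate addition to the unsaturated amide or attack through C3 of the pyranone competes with acylation at the methyl carbon. The fallback changes the electrophile to an aldehyde and corrects the oxidation level afterwards; it sets out from 7. Reduction with iBu2AlH (THF, −78 °C) would give (Z)-3-[3-(benzyloxy)-4-methoxyphenyl]-2-(methoxymethoxy)prop-2-enal F2. Aldol addition of the dianion of 8, a fast and well-known reaction with aldehydes, would give the racemic allylic alcohol 6-[(Z)-4-[3-(benzyloxy)-4-methoxyphenyl]-2-hydroxy-3-(methoxymethoxy)but-3-en-1-yl]-4-hydroxy-2H-pyran-2-one F3. Oxidation of the allylic alcohol with MnO2 in CH2Cl2–acetone comes back to the route at 9.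

Step 7. Electrophilic iodination of ring A at C6 or C8 may compete with iodination at C3, or the free dihydroflavonol may ring-contract to a 2-benzyl-2-hydroxybenzofuranone during the oxidation. The fallback oxidises before unmasking, with a hydride-abstracting quinone on a phenol-capped substrate; it sets out from 12. Acetylation (Ac2O, pyridine, DMAP) would give rac-(2R,3R)-2-[3-(benzyloxy)-4-methoxyphenyl]-3-(methoxymethoxy)-4-oxo-3,4-dihydro-2H-chromene-5,7-diyl diacetate F4. DDQ in dioxane at reflux, the established dehydrogenation of flavanone acetates, would give 2-[3-(benzyloxy)-4-methoxyphenyl]-3-(methoxymethoxy)-4-oxo-4H-chromene-5,7-diyl diacetate F5. HCl in methanol at 50 °C would then remove the acetal and both acetates and come back to the route at 14.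

Further compounds
F1 | step 5 | methyl 3,5-dioxohexanoate | CC(=O)CC(=O)CC(=O)OC
F2 | step 4 | (Z)-3-[3-(benzyloxy)-4-methoxyphenyl]-2-(methoxymethoxy)prop-2-enal | COc1ccc(/C=C(\OCOC)C=O)cc1OCc1ccccc1
F3 | step 4 | 6-[(Z)-4-[3-(benzyloxy)-4-methoxyphenyl]-2-hydroxy-3-(methoxymethoxy)but-3-en-1-yl]-4-hydroxy-2H-pyran-2-one (racemic, carbinol centre undefined) | COc1ccc(/C=C(\OCOC)C(O)Cc2cc(O)cc(=O)o2)cc1OCc1ccccc1
F4 | step 7 | rac-(2R,3R)-2-[3-(benzyloxy)-4-methoxyphenyl]-3-(methoxymethoxy)-4-oxo-3,4-dihydro-2H-chromene-5,7-diyl diacetate | COc1ccc([C@@H]2[C@@H](OCOC)C(=O)c3c(OC(C)=O)cc(OC(C)=O)cc3O2)cc1OCc1ccccc1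
F5 | step 7 | 2-[3-(benzyloxy)-4-methoxyphenyl]-3-(methoxymethoxy)-4-oxo-4H-chromene-5,7-diyl diacetate | COc1ccc(-c2oc3cc(OC(C)=O)cc(OC(C)=O)c3c(=O)c2OCOC)cc1OCc1ccccc1
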